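**Plan**
1. Retrosynthesis: the C8=C9 enol-lactone alkene is cut first (intramolecular Horner–Wadsworth–Emmons: C9 aldehyde on C10, C8 phosphonate on the butenolide). Then the C13 acetate and C6 senecioate, the 3(2H)-furanone (from a 4-hydroxy-2-yn-1-one), C2–C3 (acetylide + γ-lactone) and C5–C6 (carbonyl allylation).
2. Enabling feature: C8 is the γ-carbon of the butenolide (O–C8–C7=C11–C12=O, a vinylogous enolate position) and also one end of the only C=C inside the nine-membered ring C7–C8=C9–C10–O–C3–C4–C5–C6. C9 sits on the fully substituted, non-enolisable C10 of the furanone.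
3. Forward: 3,4-bis(hydroxymethyl)furan is the latent butenolide. A phosphonate placed on C8 by directed lithiation later blocks C8, so C–H borylation/oxidation can only oxygenate C12, and finally serves as the olefination handle.
4. Ring order: furan (bought) → temporary γ-lactone (sets C6 and C4) → opened by the C10 alkynyl fragment → 3(2H)-furanone → furan oxidised to butenolide → nine-membered ring.
5. Stereochemistry: C10 from (R)-2-methylglycidol; C6 from a catalyst-controlled iridium allylation; C4 by hydrogenation of the α-methylene lactone anti to the furyl group; C8=C9 geometry (E, C7 cis to C10) imposed by the ring.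

Key step: step 15

Remark: germacrane-type locants are used (C1 furanone C=O, C2 =CH, C3 O–C=, C4 CHMe, C5 CH2, C6 CH–O, C7/C11/C12 butenolide β-C/α-C/C=O, C8 butenolide γ-C, C9 exocyclic =CH, C10 C(Me)O, C13 CH2O). TIPS = tri(propan-2-yl)silyl, PMB = 4-methoxybenzyl. The TMBTP antipode for step 4 is assumed to be assignable from the known sense of induction with benzylic alcohols.

**Step 1**
Reactants: 1 furan-3,4-diyldimethanol
Product: 2 [4-(TIPS-oxymethyl)furan-3-yl]methanol
Conditions: 1 (2 equiv), TIPSCl (1 equiv), imidazole, DMF, 0 °C; excess 1 recovered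
Reagents that add atoms: chlorotri(propan-2-yl)silane, CC(C)[Si](Cl)(C(C)C)C(C)C
Why: Statistical monosilylation of a symmetrical diol (silyl ether formation) desymmetrises the furan; the silylated arm becomes C13 and the free arm C6.

**Step 2**
Reactants: 2 [4-(TIPS-oxymethyl)furan-3-yl]methanol
Product: 4 diethyl [3-(hydroxymethyl)-4-(TIPS-oxymethyl)furan-2-yl]phosphonate, via dilithio dianion 3 (not isolated)
Conditions: n-BuLi (2.1 equiv), THF, −78 → 0 °C; then ClP(O)(OEt)2 (1.0 equiv), −78 °C; aq NH4Cl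
Reagents that add atoms: n-butyllithium, [Li]CCCC (lithium of 3 only); diethyl chlorophosphate, CCOP(Cl)(=O)OCC
Why: Alkoxide-directed ortho-lithiation of the 3-furylmethanol dianion should occur at the adjacent α-carbon C8, and the C–Li centre is phosphorylated in preference to the alkoxide (directed ortho-metalation with electrophilic quench).

**Step 3**
Reactants: 5 methyl 2-(hydroxymethyl)prop-2-enoate
Product: 6 methyl 2-{[(tert-butoxycarbonyl)oxy]methyl}prop-2-enoate
Conditions: Boc2O, DMAP (cat.), CH2Cl2, 0 °C → rt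
Reagents that add atoms: di-tert-butyl dicarbonate, CC(C)(C)OC(=O)OC(=O)OC(C)(C)C
Why: DMAP-catalysed carbonate formation converts the Morita–Baylis–Hillman alcohol into the allyl donor needed for step 4.

**Step 4**
Reactants: 4 diethyl [3-(hydroxymethyl)-4-(TIPS-oxymethyl)furan-2-yl]phosphonate; 6 methyl 2-{[(tert-butoxycarbonyl)oxy]methyl}prop-2-enoate
Product: 8 diethyl {3-[(2S)-4-methylidene-5-oxooxolan-2-yl]-4-(TIPS-oxymethyl)furan-2-yl}phosphonate, via hydroxy ester 7 (not isolated)
Conditions: [Ir(cod)Cl]2 (2.5 mol %), TMBTP (5 mol %, antipode giving the S carbinol), 4-cyano-3-nitrobenzoic acid (10 mol %), Cs2CO3 (20 mol %), THF, 100 °C; then p-TsOH (cat.), rt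
Reagents that add atoms: none
Why: Iridium-catalysed transfer-hydrogenative 2-(alkoxycarbonyl)allylation of a primary alcohol forms C5–C6 directly from the alcohol oxidation level, the chiral cyclometalated Ir–TMBTP complex setting C6 (S), and the γ-hydroxy ester lactonises to the α-methylene-γ-butyrolactone.

**Step 5**
Reactants: 8 diethyl {3-[(2S)-4-methylidene-5-oxooxolan-2-yl]-4-(TIPS-oxymethyl)furan-2-yl}phosphonate
Product: 9 diethyl {3-[(2S,4S)-4-methyl-5-oxooxolan-2-yl]-4-(TIPS-oxymethyl)furan-2-yl}phosphonate (cis lactone)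
Conditions: H2 (1 atm), 5% Pd/C, EtOAc, 0 °C → rt, stopped after one equivalent of H2; minor trans isomer removed by chromatography
Reagents that add atoms: none
Why: Heterogeneous hydrogenation of the exocyclic alkene delivers hydrogen to the face anti to the furyl group, so the new methyl (C15) ends up cis to it and C4 becomes S; the phosphonate-deactivated furan should survive.

**Step 6**
Reactants: 10 [(2R)-2-methyloxiran-2-yl]methanol
Product: 11 (2R)-2-methyl-3-(PMB-oxy)propane-1,2-diol
Conditions: 4-methoxybenzyl alcohol (5 equiv, as solvent), NaH (0.2 equiv), 60 °C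
Reagents that add atoms: 4-methoxybenzyl alcohol, COc1ccc(CO)cc1
Why: Base-catalysed epoxide opening by the alkoxide occurs at the unhindered CH2 (SN2), so the quaternary stereocentre (future C10) is not touched; the opened arm becomes C9.

**Step 7**
Reactants: 11 (2R)-2-methyl-3-(PMB-oxy)propane-1,2-diol
Product: 12 (2S)-2-hydroxy-2-methyl-3-(PMB-oxy)propanal
Conditions: TEMPO (10 mol %), PhI(OAc)2 (1.1 equiv), CH2Cl2, rt; used crude
Reagents that add atoms: none
Why: Oxoammonium (TEMPO) oxidation is selective for the primary alcohol beside the tertiary one, and the α-carbon is quaternary so it cannot epimerise.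

**Step 8**
Reactants: 12 (2S)-2-hydroxy-2-methyl-3-(PMB-oxy)propanal
Product: 13 (2R)-2-methyl-1-(PMB-oxy)but-3-yn-2-ol
Conditions: dimethyl (1-diazo-2-oxopropyl)phosphonate (1.3 equiv), K2CO3 (2 equiv), MeOH, 0 °C → rt
Reagents that add atoms: dimethyl (1-diazo-2-oxopropyl)phosphonate, COP(=O)(OC)C(=[N+]=[N-])C(C)=O
Why: Ohira–Bestmann (Seyferth–Gilbert) homologation turns the aldehyde into the terminal alkyne (C1≡C2) under mild base without touching the quaternary carbinol.

**Step 9**
Reactants: 9 diethyl {3-[(2S,4S)-4-methyl-5-oxooxolan-2-yl]-4-(TIPS-oxymethyl)furan-2-yl}phosphonate; 13 (2R)-2-methyl-1-(PMB-oxy)but-3-yn-2-ol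
Product: 15 diethyl {3-[(1S,3S,7R)-1,7-dihydroxy-3,7-dimethyl-4-oxo-8-(PMB-oxy)oct-5-yn-1-yl]-4-(TIPS-oxymethyl)furan-2-yl}phosphonate, via dilithio alkynol 14 (not isolated)
Conditions: 13 (1.2 equiv), n-BuLi (2.4 equiv), THF, −78 °C; then 9, −78 → −40 °C; AcOH/THF quench at −78 °C, aq NH4Cl
Reagents that add atoms: n-butyllithium, [Li]CCCC (lithium of 14 only)
Why: The alkynyllithium adds once to the γ-lactone carbonyl (C2–C3 bond) to give a lithium lactolate that is stable until work-up, so over-addition is avoided; cold acidic quench should protect the C4 stereocentre (acetylide acylation by a lactone).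

**Step 10**
Reactants: 15 ynone diol; 16 3-methylbut-2-enoyl chloride
Product: 17 (1S,3S,7R)-1-[2-(diethoxyphosphoryl)-4-(TIPS-oxymethyl)furan-3-yl]-7-hydroxy-3,7-dimethyl-4-oxo-8-(PMB-oxy)oct-5-yn-1-yl 3-methylbut-2-enoate
Conditions: 16 (1.5 equiv), pyridine, DMAP (5 mol %), CH2Cl2, −20 → 0 °C
Reagents that add atoms: none
Why: Acylation is selective for the secondary C6 hydroxyl over the tertiary propargylic one, and pyridine rather than a trialkylamine limits deconjugation of the senecioyl group and epimerisation at C4; esterifying C6 now prevents later spiroketalisation onto C3.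

**Step 11**
Reactants: 17 senecioate ynone
Product: 18 (1S,3S)-1-[2-(diethoxyphosphoryl)-4-(TIPS-oxymethyl)furan-3-yl]-3-[(5S)-5-methyl-4-oxo-5-(PMB-oxymethyl)-4,5-dihydrofuran-2-yl]butyl 3-methylbut-2-enoate
Conditions: (4-CF3C6H4)3PAuCl (5 mol %), AgOTf (5 mol %), toluene (not rigorously dried), rt
Reagents that add atoms: none
Why: Gold(I)-catalysed cyclisation of a 4-hydroxyalk-2-yn-1-one gives the 3(2H)-furanone in which the carbinol carbon becomes C10, the adjacent alkyne carbon the C1 ketone, and the former ketone carbon C3; the C10–O bond is never broken, so C10 keeps its configuration.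

**Step 12**
Reactants: 18 PMB-protected furanone
Product: 19 (1S,3S)-1-[2-(diethoxyphosphoryl)-4-(TIPS-oxymethyl)furan-3-yl]-3-[(5S)-5-(hydroxymethyl)-5-methyl-4-oxo-4,5-dihydrofuran-2-yl]butyl 3-methylbut-2-enoate
Conditions: DDQ (1.3 equiv), CH2Cl2/pH 7 buffer (10:1), 0 °C → rt
Reagents that add atoms: none
Why: Oxidative PMB ether cleavage is done while the heteroaromatic ring is still the electron-poor furylphosphonate, which DDQ should not attack.

**Step 13**
Reactants: 19 furanone alcohol
Product: 21 (1S,3S)-1-[2-(diethoxyphosphoryl)-5-oxo-4-(TIPS-oxymethyl)-2,5-dihydrofuran-3-yl]-3-[(5S)-5-(hydroxymethyl)-5-methyl-4-oxo-4,5-dihydrofuran-2-yl]butyl 3-methylbut-2-enoate (both C8 epimers), via bis-boronate 20 (not isolated)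
Conditions: [Ir(OMe)(cod)]2 (3 mol %), dtbpy (6 mol %), B2pin2 (2.2 equiv), THF, rt → 50 °C; then 30% H2O2, pH 7 phosphate buffer, THF, 0 °C, under argon
Reagents that add atoms: bis(pinacolato)diboron, CC1(C)OB(OC1(C)C)B1OC(C)(C)C(C)(C)O1 (boron of 20 only); hydrogen peroxide, OO
Why: Iridium-catalysed C–H borylation can only take the one remaining furan α-C–H (C12) because C8 carries the phosphonate, the free hydroxyl being masked in passing as its O-boronate; oxidation of the furyl boronate gives the 2-hydroxyfuran, which tautomerises to the butenolide with C12 as carbonyl and C8 as the CH(P) carbon.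

**Step 14**
Reactants: 21 butenolide phosphonate alcohol
Product: 22 (1S,3S)-1-[2-(diethoxyphosphoryl)-5-oxo-4-(TIPS-oxymethyl)-2,5-dihydrofuran-3-yl]-3-[(5S)-5-formyl-5-methyl-4-oxo-4,5-dihydrofuran-2-yl]butyl 3-methylbut-2-enoate
Conditions: Dess–Martin periodinane (1.5 equiv), CH2Cl2, 0 °C → rt; filtered and used directly
Reagents that add atoms: none
Why: Dess–Martin oxidation of the neopentyl primary alcohol is run without base, which avoids retro-aldol loss of C9 from the β-hydroxy ketone.

**Step 15**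
Reactants: 22 phosphonate aldehyde
Product: 23 13-O-TIPS-13-deacetyl macrocycle (the target with OTIPS in place of OAc at C13)
Conditions: LiCl (10 equiv), iPr2NEt (5 equiv), MeCN, rt; 22 added by syringe pump over 12 h to a final concentration of about 1 mM
Reagents that add atoms: none
Why: Deprotonation at C8 (γ-CH of the butenolide, also α to phosphorus) by the amine/LiCl pair gives a phosphonate-stabilised 2-oxidofuran carbanion, which adds to the C9 aldehyde and collapses through the oxaphosphetane with loss of diethyl phosphate to the C8=C9 enol-lactone alkene (intramolecular Horner–Wadsworth–Emmons olefination). The closest known reaction types are the olefination of aldehydes with γ-phosphono butenolides and phthalide-3-phosphonates to γ-ylidene lactones, and macrocyclic HWE ring closures under Masamune–Roush conditions. It closes one ring, the nine-membered oxacycle C7–C8=C9–C10–O–C3–C4–C5–C6 (ten-membered when counted through C1–C2), by an olefination in which the new alkene is endocyclic to the new ring and exocyclic to the butenolide. No new stereocentre is formed; both C8 epimers of 22 converge on the same planar anion, and the alkene geometry is fixed as E (C7 cis to C10) because only that isomer can span the ring. The selectivities needed are ring closure over oligomerisation, secured by slow addition at high dilution, and attack on the aldehyde only, secured because C9 is the most electrophilic carbonyl and, sitting on quaternary C10, cannot enolise. C13 is carried as a silyl ether and not as the acetate so that the C8 carbanion cannot expel the C13 oxygen by vinylogous E1cB elimination.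

**Step 16**
Reactants: 23 13-O-TIPS macrocycle
Product: 24 13-deacetyl macrocycle (primary allylic alcohol at C13)
Conditions: HF·pyridine, pyridine/THF, 0 °C → rt
Reagents that add atoms: none
Why: Buffered fluoride desilylation removes the primary TIPS ether without touching the enol lactone, the furanone or the senecioate.

**Step 17**
Reactants: 24 13-deacetyl macrocycle
Product: 25 CNP0102620.1
Conditions: Ac2O, pyridine, DMAP (cat.), CH2Cl2, 0 °C
Reagents that add atoms: acetic anhydride, CC(=O)OC(C)=O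
Why: Acetylation of the only free hydroxyl installs the C13 acetate last, when C8 no longer bears a hydrogen and elimination of acetate is impossible.

**Compound list**
1 | furan-3,4-diyldimethanol | OCc1cocc1CO | starting material
2 | [4-(TIPS-oxymethyl)furan-3-yl]methanol | OCc1cocc1CO[Si](C(C)C)(C(C)C)C(C)C | intermediate
3 | dilithio dianion of 2 (C8–Li, O–Li) | [Li]OCc1c([Li])occ1CO[Si](C(C)C)(C(C)C)C(C)C | intermediate
4 | diethyl [3-(hydroxymethyl)-4-(TIPS-oxymethyl)furan-2-yl]phosphonate | CCOP(=O)(OCC)c1occ(CO[Si](C(C)C)(C(C)C)C(C)C)c1CO | intermediate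
5 | methyl 2-(hydroxymethyl)prop-2-enoate | C=C(CO)C(=O)OC | starting material
6 | methyl 2-{[(tert-butoxycarbonyl)oxy]methyl}prop-2-enoate | C=C(COC(=O)OC(C)(C)C)C(=O)OC | intermediate
7 | methyl (4S)-4-[2-(diethoxyphosphoryl)-4-(TIPS-oxymethyl)furan-3-yl]-4-hydroxy-2-methylidenebutanoate | C=C(C[C@H](O)c1c(P(=O)(OCC)OCC)occ1CO[Si](C(C)C)(C(C)C)C(C)C)C(=O)OC | intermediate
8 | diethyl {3-[(2S)-4-methylidene-5-oxooxolan-2-yl]-4-(TIPS-oxymethyl)furan-2-yl}phosphonate | C=C1C[C@@H](c2c(P(=O)(OCC)OCC)occ2CO[Si](C(C)C)(C(C)C)C(C)C)OC1=O | intermediate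
9 | diethyl {3-[(2S,4S)-4-methyl-5-oxooxolan-2-yl]-4-(TIPS-oxymethyl)furan-2-yl}phosphonate | C[C@H]1C[C@@H](c2c(P(=O)(OCC)OCC)occ2CO[Si](C(C)C)(C(C)C)C(C)C)OC1=O | intermediate
10 | [(2R)-2-methyloxiran-2-yl]methanol | OC[C@]1(C)CO1 | starting material
11 | (2R)-2-methyl-3-(PMB-oxy)propane-1,2-diol | OC[C@](O)(C)COCc1ccc(OC)cc1 | intermediate
12 | (2S)-2-hydroxy-2-methyl-3-(PMB-oxy)propanal | O=C[C@](O)(C)COCc1ccc(OC)cc1 | intermediate
13 | (2R)-2-methyl-1-(PMB-oxy)but-3-yn-2-ol | C#C[C@](O)(C)COCc1ccc(OC)cc1 | intermediate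
14 | dilithio derivative of 13 (acetylide and alkoxide) | [Li]C#C[C@](O[Li])(C)COCc1ccc(OC)cc1 | intermediate
15 | diethyl {3-[(1S,3S,7R)-1,7-dihydroxy-3,7-dimethyl-4-oxo-8-(PMB-oxy)oct-5-yn-1-yl]-4-(TIPS-oxymethyl)furan-2-yl}phosphonate | COc1ccc(COC[C@](C)(O)C#CC(=O)[C@@H](C)C[C@H](O)c2c(P(=O)(OCC)OCC)occ2CO[Si](C(C)C)(C(C)C)C(C)C)cc1 | intermediate
16 | 3-methylbut-2-enoyl chloride | CC(C)=CC(Cl)=O | starting material
17 | (1S,3S,7R)-1-[2-(diethoxyphosphoryl)-4-(TIPS-oxymethyl)furan-3-yl]-7-hydroxy-3,7-dimethyl-4-oxo-8-(PMB-oxy)oct-5-yn-1-yl 3-methylbut-2-enoate | COc1ccc(COC[C@](C)(O)C#CC(=O)[C@@H](C)C[C@H](OC(=O)C=C(C)C)c2c(P(=O)(OCC)OCC)occ2CO[Si](C(C)C)(C(C)C)C(C)C)cc1 | intermediate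
18 | (1S,3S)-1-[2-(diethoxyphosphoryl)-4-(TIPS-oxymethyl)furan-3-yl]-3-[(5S)-5-methyl-4-oxo-5-(PMB-oxymethyl)-4,5-dihydrofuran-2-yl]butyl 3-methylbut-2-enoate | COc1ccc(COC[C@]2(C)OC(=CC2=O)[C@@H](C)C[C@H](OC(=O)C=C(C)C)c3c(P(=O)(OCC)OCC)occ3CO[Si](C(C)C)(C(C)C)C(C)C)cc1 | intermediate
19 | (1S,3S)-1-[2-(diethoxyphosphoryl)-4-(TIPS-oxymethyl)furan-3-yl]-3-[(5S)-5-(hydroxymethyl)-5-methyl-4-oxo-4,5-dihydrofuran-2-yl]butyl 3-methylbut-2-enoate | OC[C@]1(C)OC(=CC1=O)[C@@H](C)C[C@H](OC(=O)C=C(C)C)c2c(P(=O)(OCC)OCC)occ2CO[Si](C(C)C)(C(C)C)C(C)C | intermediate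
20 | C12,O9-bis(pinacolboryl) derivative of 19 | CC1(C)OB(OC[C@]2(C)OC(=CC2=O)[C@@H](C)C[C@H](OC(=O)C=C(C)C)c3c(P(=O)(OCC)OCC)oc(B4OC(C)(C)C(C)(C)O4)c3CO[Si](C(C)C)(C(C)C)C(C)C)OC1(C)C | intermediate
21 | (1S,3S)-1-[2-(diethoxyphosphoryl)-5-oxo-4-(TIPS-oxymethyl)-2,5-dihydrofuran-3-yl]-3-[(5S)-5-(hydroxymethyl)-5-methyl-4-oxo-4,5-dihydrofuran-2-yl]butyl 3-methylbut-2-enoate (C8 epimers) | OC[C@]1(C)OC(=CC1=O)[C@@H](C)C[C@H](OC(=O)C=C(C)C)C2=C(CO[Si](C(C)C)(C(C)C)C(C)C)C(=O)OC2P(=O)(OCC)OCC | intermediate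
22 | (1S,3S)-1-[2-(diethoxyphosphoryl)-5-oxo-4-(TIPS-oxymethyl)-2,5-dihydrofuran-3-yl]-3-[(5S)-5-formyl-5-methyl-4-oxo-4,5-dihydrofuran-2-yl]butyl 3-methylbut-2-enoate (C8 epimers) | O=C[C@]1(C)OC(=CC1=O)[C@@H](C)C[C@H](OC(=O)C=C(C)C)C2=C(CO[Si](C(C)C)(C(C)C)C(C)C)C(=O)OC2P(=O)(OCC)OCC | intermediate
23 | (4S,6S,8E,10S)-13-O-TIPS-13-deacetyl macrocycle (target with OTIPS at C13) | CC(C)[Si](OCC1=C2/C(=C\[C@]3(C)OC(=CC3=O)[C@@H](C)C[C@@H]2OC(=O)C=C(C)C)OC1=O)(C(C)C)C(C)C | intermediate
24 | (4S,6S,8E,10S)-13-deacetyl macrocycle (13-hydroxy) | OCC1=C2/C(=C\[C@]3(C)OC(=CC3=O)[C@@H](C)C[C@@H]2OC(=O)C=C(C)C)OC1=O | intermediate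
25 | CNP0102620.1, (4S,6S,8E,10S)-13-acetoxy-3,10-epoxy-1-oxogermacra-2,7(11),8-trien-12,8-olide 6-(3-methylbut-2-enoate) | CC(=O)OCC1=C2/C(=C\[C@]3(C)OC(=CC3=O)[C@@H](C)C[C@@H]2OC(=O)C=C(C)C)OC1=O | target

**Totals**
Total step count: 17. Longest linear sequence: 13 steps (1, 2, 4, 5, 9–17).

**Steps most likely to fail**

Step 15. Oligomerisation may outrun ring closure, or the base may trigger loss of the C9 formyl group (retro-Claisen/retro-aldol cleavage at C9–C10, which would also scramble C10). The fallback sets out from 22 and moves the ring closure to a Lewis-acid-mediated C–C bond formation in which no free alkoxide exists. Treatment of 22 with TBSOTf and Et3N in dilute CH2Cl2 should generate the 2-silyloxy-5-phosphonofuran in the flask and close the ring by an intramolecular vinylogous Mukaiyama aldol addition, giving the silyl-trapped cyclic β-silyloxy phosphonate F1. The alkene is then made in a separate operation from the preformed ring: fluoride (TBAF buffered with AcOH, THF, 0 °C) frees the C9 alkoxide, which should collapse onto phosphorus and eliminate diethyl phosphate. The route is rejoined at 23.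

Step 13. Borylation may be slow at the flanked α-position, may take place at another C–H, or the boron hydride may reduce a conjugated C=C. The fallback sets out from 17 and replaces C–H activation by electrophilic halogenation and cross-coupling. NBS (1 equiv, DMF, −20 °C) should brominate the only free furan α-position, before the bromination-prone furanone exists, to give the bromofuran ynone F2. The gold-catalysed cyclisation of step 11 then gives the bromofuran furanone F3, and DDQ gives the bromofuran alcohol F4. Miyaura borylation (B2pin2, KOAc, Pd(dppf)Cl2, dioxane, 80 °C) should give the C12 boronate F5, which is oxidised with buffered H2O2 as in step 13. The route is rejoined at 21.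

Step 4. Conversion or enantioselectivity may be poor because the carbinol is flanked by the phosphoryl group, and the alkoxide may cyclise onto phosphorus at 100 °C. The fallback sets out from 4 and separates oxidation from C–C bond formation. MnO2 oxidation gives the furaldehyde F6. A chromium-catalysed asymmetric Nozaki–Hiyama-type 2-(alkoxycarbonyl)allylation with ethyl 2-(bromomethyl)acrylate (CrCl2, chiral carbazole bis(oxazoline) ligand, Mn, TMSCl, rt) should then give the (S)-hydroxy ethyl ester F7. Acid-catalysed lactonisation rejoins the route at 8.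

**Further compounds**
F1 | step 15 | cyclic C9-(tert-butyldimethylsilyloxy) C8-(diethoxyphosphoryl) aldol adduct (13-O-TIPS, C8/C9 diastereomers) | CC(C)[Si](OCC1=C2C(P(=O)(OCC)OCC)(OC1=O)C(O[Si](C)(C)C(C)(C)C)[C@]3(C)OC(=CC3=O)[C@@H](C)C[C@@H]2OC(=O)C=C(C)C)(C(C)C)C(C)C
F2 | step 13 | C12-bromo derivative of 17 | COc1ccc(COC[C@](C)(O)C#CC(=O)[C@@H](C)C[C@H](OC(=O)C=C(C)C)c2c(P(=O)(OCC)OCC)oc(Br)c2CO[Si](C(C)C)(C(C)C)C(C)C)cc1
F3 | step 13 | C12-bromo derivative of 18 | COc1ccc(COC[C@]2(C)OC(=CC2=O)[C@@H](C)C[C@H](OC(=O)C=C(C)C)c3c(P(=O)(OCC)OCC)oc(Br)c3CO[Si](C(C)C)(C(C)C)C(C)C)cc1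
F4 | step 13 | C12-bromo derivative of 19 | OC[C@]1(C)OC(=CC1=O)[C@@H](C)C[C@H](OC(=O)C=C(C)C)c2c(P(=O)(OCC)OCC)oc(Br)c2CO[Si](C(C)C)(C(C)C)C(C)C
F5 | step 13 | C12-pinacolboryl derivative of 19 | OC[C@]1(C)OC(=CC1=O)[C@@H](C)C[C@H](OC(=O)C=C(C)C)c2c(P(=O)(OCC)OCC)oc(B3OC(C)(C)C(C)(C)O3)c2CO[Si](C(C)C)(C(C)C)C(C)C
F6 | step 4 | diethyl [3-formyl-4-(TIPS-oxymethyl)furan-2-yl]phosphonate | CCOP(=O)(OCC)c1occ(CO[Si](C(C)C)(C(C)C)C(C)C)c1C=O
F7 | step 4 | ethyl (4S)-4-[2-(diethoxyphosphoryl)-4-(TIPS-oxymethyl)furan-3-yl]-4-hydroxy-2-methylidenebutanoate | C=C(C[C@H](O)c1c(P(=O)(OCC)OCC)occ1CO[Si](C(C)C)(C(C)C)C(C)C)C(=O)OCC
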